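**Retrosynthetic overview**
- The only ring, the 14-membered lactone, is closed at O13–C1 (Yamaguchi) on a seco acid carrying a 3,5-acetonide and 11,15-silyl ethers; global deprotection follows.
- The seco chain comes from a C10–C11 syn-aldol (Mukaiyama, Felkin/1,3-anti) between a C1–C10 ethyl ketone (West fragment) and a C11–C16 aldehyde (East fragment).
- West fragment: C4–C5 anti-aldol of a β-ketoimide (C2 from cinchona-catalysed methylketene dimerisation) with (2R,4R)-2,4-dimethyl-5-oxoheptanal, then 1,3-anti reduction (C3).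
- The keto-aldehyde (C6–C7 bond, C6 and C8): proposed dual-amine Michael addition/enantioselective protonation of propanal with 2-methylpent-1-en-3-one.
- East fragment: phosphoramide/SiCl4-catalysed anti-aldol of a tert-butyl propanoate ketene acetal with tiglaldehyde (C12, C13), then anti-selective hydroboration of the E-alkene (C14, C15).

Assumptions: locants C1–C16 are those of the seco acid (C1 lactone carbonyl, C13 lactone-oxygen carbon); 2-methylpent-1-en-3-one is bought stabilised; each chiral catalyst whose hand is named is the antipode expected from its usual model and is swapped for its mirror image (pseudo-enantiomer for the cinchona base) if a first run shows the opposite sense.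

**Step 1**
Reactants: 1 propanoyl chloride (2 equiv), 2 1,3-oxazolidin-2-one
Product: 4 3-[(2R)-2-methyl-3-oxopentanoyl]-1,3-oxazolidin-2-one, via methylketene dimer 3 (not isolated)
Conditions: iPr2NEt, O-trimethylsilylquinine (5 mol%), CH2Cl2, rt; pentane, filter; then N-lithio-2 (2, n-BuLi, THF), −78 °C; aq NH4Cl
Reagents that add atoms: none
Why: Cinchona-base-catalysed asymmetric ketene dimerisation (the chiral ammonium enolate of methylketene acylates a second ketene and sets C2 as R), then N-acylation of the lithiated oxazolidinone by the β-lactone, the C2–H being shielded from enolisation by A(1,3) strain as in Evans β-ketoimides.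

**Step 2**
Reactants: 5 propanal, 6 2-methylpent-1-en-3-one
Product: 7 (2R,4R)-2,4-dimethyl-5-oxoheptanal
Conditions: (S)-α,α-diphenylprolinol trimethylsilyl ether (10 mol%), N1,N1-diethyl-3,3-dimethylbutane-1,2-diamine·TfOH (10 mol%, enantiomer giving the 4R centre of 7), 4-nitrophenol (20 mol%), CHCl3, 0 °C, 5 (3 equiv) added over 6 h
Reagents that add atoms: none
Why: Proposed new method: dual-amine relay Michael addition with enantioselective protonation; the diarylprolinol silyl ether turns 5 into an E-enamine that attacks the β-carbon of 6 from its unshielded face (sets C2 of 7, C6 of the target) while 6 is activated as the iminium ion of the primary–tertiary diamine salt, whose pendant ammonium N–H then protonates the resulting ketone-derived enamine on one face (sets C4 of 7, C8) before hydrolysis, so each of the two 1,3-related centres has its own catalyst and the anti (R,R) isomer is addressed by pairing the right antipodes; the closest known reaction types are the diarylprolinol-ether-catalysed Michael addition of aldehydes to α-unsubstituted vinyl ketones and the primary-amine-catalysed conjugate addition/enamine protonation of α-substituted vinyl ketones with indole and thiol nucleophiles.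

**Step 3**
Reactants: 4 3-[(2R)-2-methyl-3-oxopentanoyl]-1,3-oxazolidin-2-one, 7 (2R,4R)-2,4-dimethyl-5-oxoheptanal
Product: 8 3-[(2R,4S,5S,6R,8R)-5-hydroxy-2,4,6,8-tetramethyl-3,9-dioxoundecanoyl]-1,3-oxazolidin-2-one
Conditions: 4, Cy2BCl, Me2NEt, Et2O, 0 °C; then 7, −78 to −20 °C; H2O2, MeOH, pH 7 buffer
Reagents that add atoms: none
Why: Evans-type anti-selective boron aldol of the E-enol borinate of the β-ketoimide, in which the C2 methyl centre directs the anti,anti adduct (C4, C5) and the α-methyl aldehyde reacts with Felkin–Anh selectivity (C5/C6 syn), a matched pair, the aldehyde reacting ahead of the C9 ketone.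

**Step 4**
Reactants: 8 3-[(2R,4S,5S,6R,8R)-5-hydroxy-2,4,6,8-tetramethyl-3,9-dioxoundecanoyl]-1,3-oxazolidin-2-one
Product: 9 3-[(2R,3R,4S,5S,6R,8R)-3,5-dihydroxy-2,4,6,8-tetramethyl-9-oxoundecanoyl]-1,3-oxazolidin-2-one
Conditions: Me4NBH(OAc)3, MeCN/AcOH, −30 °C
Reagents that add atoms: none
Why: Evans–Saksena hydroxyl-directed reduction, with intramolecular hydride delivery from the C5 alkoxyborohydride through a chair transition state giving the 3,5-anti diol (3R) and leaving the remote C9 ketone untouched.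

**Step 5**
Reactants: 9 3-[(2R,3R,4S,5S,6R,8R)-3,5-dihydroxy-2,4,6,8-tetramethyl-9-oxoundecanoyl]-1,3-oxazolidin-2-one
Product: 10 3-[(2R)-2-[(4R,5S,6S)-2,2,5-trimethyl-6-[(2R,4R)-4-methyl-5-oxoheptan-2-yl]-1,3-dioxan-4-yl]propanoyl]-1,3-oxazolidin-2-one
Conditions: 2,2-dimethoxypropane, PPTS (cat.), acetone, rt
Reagents that add atoms: 2,2-dimethoxypropane COC(C)(C)OC
Why: Acid-catalysed transketalisation ties the anti-1,3-diol into its acetonide (blocking δ-lactonisation later) without touching a stereocentre.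

**Step 6**
Reactants: 11 tert-butyl propanoate
Product: 12 (E)-tert-butyl[(1-tert-butoxyprop-1-en-1-yl)oxy]dimethylsilane
Conditions: LiN(iPr)2, THF, −78 °C; then TBSCl, DMPU, −78 °C to rt
Reagents that add atoms: tert-butyldimethylsilyl chloride CC(C)(C)[Si](C)(C)Cl
Why: Kinetic ester deprotonation through the Ireland chair transition state gives the E-enolate, which is O-silylated to the E-silyl ketene acetal.

**Step 7**
Reactants: 12 (E)-tert-butyl[(1-tert-butoxyprop-1-en-1-yl)oxy]dimethylsilane, 13 (2E)-2-methylbut-2-enal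
Product: 14 tert-butyl (2S,3R,4E)-3-hydroxy-2,4-dimethylhex-4-enoate
Conditions: SiCl4 (1.1 equiv), Denmark's (R,R)-binaphthyldiamine-derived bisphosphoramide with pentane-1,5-diyl linker (2 mol%), CH2Cl2, −78 °C; sat. aq NaHCO3
Reagents that add atoms: none
Why: Lewis-base-activated Lewis-acid (phosphoramide-bound trichlorosilyl cation) Mukaiyama aldol through an open transition state, anti-selective for propanoate ketene acetals and enantioface-selective on the conjugated aldehyde, sets C12 and C13 on an achiral acceptor.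

**Step 8**
Reactants: 14 tert-butyl (2S,3R,4E)-3-hydroxy-2,4-dimethylhex-4-enoate
Product: 15 tert-butyl (2S,3S,4S,5S)-3,5-dihydroxy-2,4-dimethylhexanoate
Conditions: 9-BBN (3 equiv), THF, 0 to 40 °C; then H2O2, aq NaOH, 0 °C
Reagents that add atoms: hydrogen peroxide OO
Why: Still–Barrish-type substrate-controlled hydroboration, with syn addition to the E-trisubstituted alkene (C14/C15 anti) on the face anti to the carbinol substituent in the allylic-strain-minimised conformer (C13/C14 anti), boron going to the less substituted C15 and oxidation proceeding with retention.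

**Step 9**
Reactants: 15 tert-butyl (2S,3S,4S,5S)-3,5-dihydroxy-2,4-dimethylhexanoate
Product: 17 tert-butyl (2S,3S,4S,5S)-5-[(tert-butyldimethylsilyl)oxy]-2,4-dimethyl-3-[(triethylsilyl)oxy]hexanoate, via C15 mono-TBS ether 16 (not isolated)
Conditions: TBSCl (1.1 equiv), imidazole, DMF, 0 °C; then TESCl (1.5 equiv), DMAP (cat.), rt
Reagents that add atoms: tert-butyldimethylsilyl chloride CC(C)(C)[Si](C)(C)Cl; triethylsilyl chloride CC[Si](Cl)(CC)CC
Why: Steric differentiation in a sequential silylation, the methyl carbinol (C15–OH) taking the bulky TBS group first and the hindered C13–OH then being capped with the smaller, selectively removable TES group.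

**Step 10**
Reactants: 17 tert-butyl (2S,3S,4S,5S)-5-[(tert-butyldimethylsilyl)oxy]-2,4-dimethyl-3-[(triethylsilyl)oxy]hexanoate
Product: 18 (2R,3R,4S,5S)-5-[(tert-butyldimethylsilyl)oxy]-2,4-dimethyl-3-[(triethylsilyl)oxy]hexan-1-ol
Conditions: iBu2AlH (2.5 equiv), CH2Cl2, −78 to 0 °C; aq potassium sodium tartrate
Reagents that add atoms: none
Why: Hydride reduction of the ester to the primary alcohol, silyl ethers being inert (descriptors change only through priorities).

**Step 11**
Reactants: 18 (2R,3R,4S,5S)-5-[(tert-butyldimethylsilyl)oxy]-2,4-dimethyl-3-[(triethylsilyl)oxy]hexan-1-ol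
Product: 19 (2S,3S,4S,5S)-5-[(tert-butyldimethylsilyl)oxy]-2,4-dimethyl-3-[(triethylsilyl)oxy]hexanal
Conditions: Dess–Martin periodinane, NaHCO3, CH2Cl2, 0 °C to rt; used crude
Reagents that add atoms: none
Why: Buffered Dess–Martin oxidation gives the α-chiral aldehyde without epimerisation.

**Step 12**
Reactants: 10 3-[(2R)-2-[(4R,5S,6S)-2,2,5-trimethyl-6-[(2R,4R)-4-methyl-5-oxoheptan-2-yl]-1,3-dioxan-4-yl]propanoyl]-1,3-oxazolidin-2-one, 19 (2S,3S,4S,5S)-5-[(tert-butyldimethylsilyl)oxy]-2,4-dimethyl-3-[(triethylsilyl)oxy]hexanal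
Product: 21 C1–C16 aldol adduct (N-acyl oxazolidinone; 3,5-acetonide; 9-ketone; 11-OH; 13-OTES; 15-OTBS), via Z-enolsilane 20 (not isolated)
Conditions: 10, TMSOTf, Et3N, CH2Cl2, −78 to 0 °C; pentane, filter, concentrate; then 19, BF3·OEt2, CH2Cl2, −78 °C; aq NaHCO3
Reagents that add atoms: trimethylsilyl trifluoromethanesulfonate C[Si](C)(C)OS(=O)(=O)C(F)(F)F (silyl group of 20)
Why: Mukaiyama aldol of the Z-enolsilane through an open transition state gives the C10/C11 syn adduct, and for this α-methyl-β-silyloxy aldehyde with anti substituents Felkin–Anh and 1,3-anti induction reinforce each other to set 11R with C11/C12 syn.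

**Step 13**
Reactants: 21 C1–C16 aldol adduct
Product: 22 11-O-TBS ether of 21
Conditions: TBSOTf, 2,6-lutidine, CH2Cl2, −78 to 0 °C
Reagents that add atoms: tert-butyldimethylsilyl trifluoromethanesulfonate CC(C)(C)[Si](C)(C)OS(=O)(=O)C(F)(F)F
Why: Silyl triflate protection of the hindered C11 carbinol blocks 12-membered lactonisation and retro-aldol, the weak base leaving the ketone α-centres alone.

**Step 14**
Reactants: 22 11-O-TBS ether of 21
Product: 23 C1 carboxylic acid (3,5-acetonide; 11,15-bis-OTBS; 13-OTES)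
Conditions: LiOH, H2O2, THF/H2O, 0 °C; Na2SO3; NaHSO4 to pH 4
Reagents that add atoms: hydrogen peroxide OO
Why: Hydroperoxide attacks the exocyclic imide carbonyl selectively (Evans LiOOH cleavage) and frees the acid without epimerising C2.

**Step 15**
Reactants: 23 C1 carboxylic acid
Product: 24 13-hydroxy seco acid (3,5-acetonide; 11,15-bis-OTBS)
Conditions: HF·pyridine, pyridine, THF, 0 °C
Reagents that add atoms: none
Why: Buffered fluoride cleaves the triethylsilyl ether much faster than the two TBS ethers and spares the acetonide, unveiling only the C13 hydroxyl.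

**Step 16**
Reactants: 24 13-hydroxy seco acid
Product: 26 protected macrolactone (3,5-acetonide; 11,15-bis-OTBS), via mixed anhydride 25 (not isolated)
Conditions: 2,4,6-trichlorobenzoyl chloride, Et3N, THF, rt; then slow addition to DMAP, toluene, 80 °C (final 1 mM)
Reagents that add atoms: 2,4,6-trichlorobenzoyl chloride O=C(Cl)c1c(Cl)cc(Cl)cc1Cl (acyl group of 25)
Why: Yamaguchi macrolactonisation, DMAP-mediated acyl transfer from the mixed anhydride to the only free hydroxyl at high dilution, closes the 14-membered ring with retention at C13.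

**Step 17**
Reactants: 26 protected macrolactone
Product: 27 (3R,4R,5S,6S,7R,9R,11S,12R,13R,14S)-4,6,12-trihydroxy-14-[(2S,3S)-3-hydroxybutan-2-yl]-3,5,7,9,11,13-hexamethyl-1-oxacyclotetradecane-2,10-dione
Conditions: 48% aq HF, MeCN, 0 °C to rt
Reagents that add atoms: none
Why: Aqueous HF removes both TBS ethers and hydrolyses the labile anti-diol acetonide in one operation under conditions too mild for lactone opening or β-elimination.

**Compound list**
1 | propanoyl chloride | CCC(=O)Cl | starting material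
2 | 1,3-oxazolidin-2-one | O=C1NCCO1 | starting material
3 | (3R,4Z)-4-ethylidene-3-methyloxetan-2-one (methylketene dimer) | C/C=C1\OC(=O)[C@@H]1C | intermediate (not isolated)
4 | 3-[(2R)-2-methyl-3-oxopentanoyl]-1,3-oxazolidin-2-one | CCC(=O)[C@@H](C)C(=O)N1CCOC1=O | intermediate
5 | propanal | CCC=O | starting material
6 | 2-methylpent-1-en-3-one | CCC(=O)C(C)=C | starting material
7 | (2R,4R)-2,4-dimethyl-5-oxoheptanal | CCC(=O)[C@H](C)C[C@@H](C)C=O | intermediate
8 | 3-[(2R,4S,5S,6R,8R)-5-hydroxy-2,4,6,8-tetramethyl-3,9-dioxoundecanoyl]-1,3-oxazolidin-2-one | CCC(=O)[C@H](C)C[C@@H](C)[C@H](O)[C@H](C)C(=O)[C@@H](C)C(=O)N1CCOC1=O | intermediate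
9 | 3-[(2R,3R,4S,5S,6R,8R)-3,5-dihydroxy-2,4,6,8-tetramethyl-9-oxoundecanoyl]-1,3-oxazolidin-2-one | CCC(=O)[C@H](C)C[C@@H](C)[C@H](O)[C@H](C)[C@@H](O)[C@@H](C)C(=O)N1CCOC1=O | intermediate
10 | 3-[(2R)-2-[(4R,5S,6S)-2,2,5-trimethyl-6-[(2R,4R)-4-methyl-5-oxoheptan-2-yl]-1,3-dioxan-4-yl]propanoyl]-1,3-oxazolidin-2-one (3,5-acetonide of 9) | CCC(=O)[C@H](C)C[C@@H](C)[C@H](O1)[C@H](C)[C@@H](OC1(C)C)[C@@H](C)C(=O)N2CCOC2=O | intermediate
11 | tert-butyl propanoate | CCC(=O)OC(C)(C)C | starting material
12 | (E)-tert-butyl[(1-tert-butoxyprop-1-en-1-yl)oxy]dimethylsilane | C/C=C(/O[Si](C)(C)C(C)(C)C)OC(C)(C)C | intermediate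
13 | (2E)-2-methylbut-2-enal (tiglaldehyde) | C/C=C(\C)C=O | starting material
14 | tert-butyl (2S,3R,4E)-3-hydroxy-2,4-dimethylhex-4-enoate | C/C=C(\C)[C@H](O)[C@H](C)C(=O)OC(C)(C)C | intermediate
15 | tert-butyl (2S,3S,4S,5S)-3,5-dihydroxy-2,4-dimethylhexanoate | C[C@H](O)[C@H](C)[C@H](O)[C@H](C)C(=O)OC(C)(C)C | intermediate
16 | tert-butyl (2S,3S,4R,5S)-5-[(tert-butyldimethylsilyl)oxy]-3-hydroxy-2,4-dimethylhexanoate | C[C@H](O[Si](C)(C)C(C)(C)C)[C@H](C)[C@H](O)[C@H](C)C(=O)OC(C)(C)C | intermediate (not isolated)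
17 | tert-butyl (2S,3S,4S,5S)-5-[(tert-butyldimethylsilyl)oxy]-2,4-dimethyl-3-[(triethylsilyl)oxy]hexanoate | C[C@H](O[Si](C)(C)C(C)(C)C)[C@H](C)[C@H](O[Si](CC)(CC)CC)[C@H](C)C(=O)OC(C)(C)C | intermediate
18 | (2R,3R,4S,5S)-5-[(tert-butyldimethylsilyl)oxy]-2,4-dimethyl-3-[(triethylsilyl)oxy]hexan-1-ol | C[C@H](O[Si](C)(C)C(C)(C)C)[C@H](C)[C@H](O[Si](CC)(CC)CC)[C@H](C)CO | intermediate
19 | (2S,3S,4S,5S)-5-[(tert-butyldimethylsilyl)oxy]-2,4-dimethyl-3-[(triethylsilyl)oxy]hexanal | C[C@H](O[Si](C)(C)C(C)(C)C)[C@H](C)[C@H](O[Si](CC)(CC)CC)[C@H](C)C=O | intermediate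
20 | (Z)-C9 trimethylsilyl enol ether (C9=C10) of ketone 10 | C/C=C(\O[Si](C)(C)C)[C@H](C)C[C@@H](C)[C@H](O1)[C@H](C)[C@@H](OC1(C)C)[C@@H](C)C(=O)N2CCOC2=O | intermediate (not isolated)
21 | 3-[15-(tert-butyldimethylsilyloxy)-11-hydroxy-3,5-(isopropylidenedioxy)-2,4,6,8,10,12,14-heptamethyl-9-oxo-13-(triethylsilyloxy)hexadecanoyl]-1,3-oxazolidin-2-one (centres spatially as in 27) | C[C@H](O[Si](C)(C)C(C)(C)C)[C@H](C)[C@H](O[Si](CC)(CC)CC)[C@H](C)[C@@H](O)[C@H](C)C(=O)[C@H](C)C[C@@H](C)[C@H](O1)[C@H](C)[C@@H](OC1(C)C)[C@@H](C)C(=O)N2CCOC2=O | intermediate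
22 | 11-O-tert-butyldimethylsilyl ether of 21 | C[C@H](O[Si](C)(C)C(C)(C)C)[C@H](C)[C@H](O[Si](CC)(CC)CC)[C@H](C)[C@@H](O[Si](C)(C)C(C)(C)C)[C@H](C)C(=O)[C@H](C)C[C@@H](C)[C@H](O1)[C@H](C)[C@@H](OC1(C)C)[C@@H](C)C(=O)N2CCOC2=O | intermediate
23 | 11,15-bis(tert-butyldimethylsilyloxy)-3,5-(isopropylidenedioxy)-2,4,6,8,10,12,14-heptamethyl-9-oxo-13-(triethylsilyloxy)hexadecanoic acid | C[C@H](O[Si](C)(C)C(C)(C)C)[C@H](C)[C@H](O[Si](CC)(CC)CC)[C@H](C)[C@@H](O[Si](C)(C)C(C)(C)C)[C@H](C)C(=O)[C@H](C)C[C@@H](C)[C@H](O1)[C@H](C)[C@@H](OC1(C)C)[C@@H](C)C(=O)O | intermediate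
24 | 11,15-bis(tert-butyldimethylsilyloxy)-13-hydroxy-3,5-(isopropylidenedioxy)-2,4,6,8,10,12,14-heptamethyl-9-oxohexadecanoic acid (seco acid) | C[C@H](O[Si](C)(C)C(C)(C)C)[C@H](C)[C@H](O)[C@H](C)[C@@H](O[Si](C)(C)C(C)(C)C)[C@H](C)C(=O)[C@H](C)C[C@@H](C)[C@H](O1)[C@H](C)[C@@H](OC1(C)C)[C@@H](C)C(=O)O | intermediate
25 | 2,4,6-trichlorobenzoic mixed anhydride of 24 | C[C@H](O[Si](C)(C)C(C)(C)C)[C@H](C)[C@H](O)[C@H](C)[C@@H](O[Si](C)(C)C(C)(C)C)[C@H](C)C(=O)[C@H](C)C[C@@H](C)[C@H](O1)[C@H](C)[C@@H](OC1(C)C)[C@@H](C)C(=O)OC(=O)c2c(Cl)cc(Cl)cc2Cl | intermediate (not isolated)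
26 | 11,15-bis-O-tert-butyldimethylsilyl-3,5-O-isopropylidene derivative of 27 | C[C@H](O[Si](C)(C)C(C)(C)C)[C@H](C)[C@H](O1)[C@H](C)[C@@H](O[Si](C)(C)C(C)(C)C)[C@H](C)C(=O)[C@H](C)C[C@@H](C)[C@H](O2)[C@H](C)[C@@H](OC2(C)C)[C@@H](C)C1=O | intermediate
27 | (3R,4R,5S,6S,7R,9R,11S,12R,13R,14S)-4,6,12-trihydroxy-14-[(2S,3S)-3-hydroxybutan-2-yl]-3,5,7,9,11,13-hexamethyl-1-oxacyclotetradecane-2,10-dione (CNP0244358.2) | C[C@@H]1[C@@H](O)[C@H](C)C(=O)[C@H](C)C[C@@H](C)[C@H](O)[C@H](C)[C@@H](O)[C@@H](C)C(=O)O[C@H]1[C@@H](C)[C@H](C)O | target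

**Step count and risks**
Total: 17 steps. Longest linear sequence: 12 steps (steps 6–17, from tert-butyl propanoate).

Most likely to fail:

1. Step 2 (the proposed new method). The primary amine may be tied up by propanal, and control of the protonation at C8 is unproven. Fallback with known chemistry, setting out from 5 and coming back at 7:
   - Propanal 5 is α-hydroxymethylated with aqueous formaldehyde under (R)-α,α-diphenylprolinol trimethylsilyl ether catalysis (toluene/pH 7 buffer) to (2S)-3-hydroxy-2-methylpropanal F1.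
   - F1 is trapped in the same flask by Wittig olefination with 2-(triphenylphosphoranylidene)pentan-3-one to give (4E,6R)-7-hydroxy-4,6-dimethylhept-4-en-3-one F2.
   - Catalyst-controlled hydrogenation of the trisubstituted enone with [Ir(cod)(tBu-PHOX)][B(C6H3(CF3)2)4] of the required handedness under H2 sets the ketone α-centre (helped by allylic strain from C6) and gives (4R,6R)-7-hydroxy-4,6-dimethylheptan-3-one F3.
   - TEMPO/PhI(OAc)2 oxidation of the primary alcohol returns 7.

2. Step 12 (fragment union). Syn/anti selectivity of the open transition state and the regiochemistry of silyl enol ether formation next to the C8 centre are the weak points. Fallback setting out from 10 and 19 and coming back at 21: switch from substrate control to a closed, reagent-controlled transition state. Ketone 10 is enolised with diisopinocampheylboron triflate (Ipc2BOTf, antipode chosen for 10S,11R) and iPr2NEt in CH2Cl2 at −78 °C to the Z-enol borinate, 19 is added (Paterson syn-aldol), and the boron aldolate is cleaved with H2O2. This makes no new compound (F0).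

3. Step 16 (macrolactonisation). This seco acid is a diastereomer of the well-studied erythronolide series and may lack the usual preorganisation. Fallback setting out from 24 and coming back at 26: Corey–Nicolaou/Gerlach double activation. Acid 24 is converted with 2,2'-dipyridyl disulfide and PPh3 into the isolable S-(pyridin-2-yl) thioester of 24 F4. F4 is cyclised by slow addition to AgOTf in toluene at 80 °C, so ring closure proceeds by internal proton relay and silver activation of a neutral thioester and not by DMAP transfer from a mixed anhydride.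

**Further compounds**
F1 | step 2 | (2S)-3-hydroxy-2-methylpropanal | O=C[C@@H](C)CO
F2 | step 2 | (4E,6R)-7-hydroxy-4,6-dimethylhept-4-en-3-one | CCC(=O)/C(C)=C/[C@@H](C)CO
F3 | step 2 | (4R,6R)-7-hydroxy-4,6-dimethylheptan-3-one | CCC(=O)[C@H](C)C[C@@H](C)CO
F0 | step 12 | none | none
F4 | step 16 | S-(pyridin-2-yl) thioester of 24 | C[C@H](O[Si](C)(C)C(C)(C)C)[C@H](C)[C@H](O)[C@H](C)[C@@H](O[Si](C)(C)C(C)(C)C)[C@H](C)C(=O)[C@H](C)C[C@@H](C)[C@H](O1)[C@H](C)[C@@H](OC1(C)C)[C@@H](C)C(=O)Sc2ccccn2
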